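The vessel was a closed, stirred flask in which a racemic substrate met a single-handed catalyst under a held gas, and I had to say what stood in it at the end of the run.

| setting | alder | oak | larch | flask |
|---|---|---|---|---|
| left-handed substrate | 0.010 M | 0.015 M | 0.020 M | 0.020 M |
| right-handed substrate | 0.010 M | 0.015 M | 0.020 M | 0.020 M |
| gas | 1.3 mM (held) | 1.3 mM (held) | 1.3 mM (held) | 1.3 mM (held) |
| free catalyst | 1 mM | 1 mM | 1.5 mM | 1.0 mM |
| added ligand | 0.75 mM | 0.75 mM | 0.75 mM | 0.75 mM |
| remark | run made earlier | run made earlier | run made earlier |  |
| time |  |  |  | 6.0 h |

| run | time / h | left-handed substrate / % | right-handed substrate / % | left-handed product / % |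
|---|---|---|---|---|
| alder | 0.500 | 46 | 49 | 1 |
| alder | 0.833 | 48 | 51 | 4 |
| alder | 1.33 | 39 | 46 | 7 |
| alder | 2.00 | 37 | 46 | 13 |
| alder | 4.00 | 31 | 43 | 24 |
| alder | 6.00 | 23 | 36 | 33 |
| oak | 1.00 | 40 | 47 | 6 |
| oak | 2.00 | 43 | 50 | 11 |
| oak | 3.00 | 37 | 44 | 15 |
| oak | 4.00 | 32 | 46 | 24 |
| oak | 5.00 | 29 | 42 | 26 |
| oak | 6.00 | 28 | 41 | 34 |
| larch | 0.500 | 45 | 50 | 4 |
| larch | 1.50 | 38 | 47 | 12 |
| larch | 3.00 | 32 | 44 | 26 |
| larch | 4.00 | 30 | 41 | 26 |
| larch | 6.00 | 20 | 39 | 38 |

(readings scatter by 2 percentage points)

- part of the left-handed substrate and right-handed substrate charged together that has reacted at 6.0 h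
- excess of left-handed product over right-handed product in the product at 6.0 h
- excess of right-handed substrate over left-handed substrate among what is left of the two at 6.0 h

- free catalyst is single-handed; left-handed substrate and right-handed substrate are mirror images of each other, charged as a racemate, each of them at the stated concentration
- at the start none of reagent is dissolved
- what may be going on: free catalyst + left-handed substrate <-> catalyst intermediate A; free catalyst + right-handed substrate <-> catalyst intermediate B; reagent + catalyst intermediate A -> free catalyst + left-handed product; reagent + catalyst intermediate B -> free catalyst + right-handed product; gas <-> reagent; left-handed substrate <-> right-handed substrate; free catalyst + added ligand <-> idle complex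
- an excess is the difference of the two amounts in percent of their sum
- an excess is below zero if the other one leads

I began with the end state. The two substrates interconvert and each can pass through the catalyst to product, so the charge had to finish as product, and the question was how far along that road 6.0 h would carry it. Larch, with the flask's substrate charge, gave 10.9 for its turnover number, meaning the fraction of the charge gone from the two substrates by 6.00 h, times the charge over the catalyst charged. This is a reading, and it carries the scatter of two readings. The flask holds the same substrate with 1.0 mM of catalyst in place of 1.5 mM, so the same count gave a reacted fraction of 27.3%, and I committed to that.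

The weak link was carrying a count over from a run with a different catalyst charge against the same ligand. I reforged it from alder and oak, which share the flask's catalyst charge. Their counts were 8.20 and 9.30, and one more equal step of substrate reaches the flask, giving 10.4 and a fraction of 26.0%. This route shares no reading with larch, so I stayed with 27.3%.

The forecast gave c 33% (28% to 38%), above my figure, eP 82% (68% to 92%) and eS 20% (13% to 28%), holding that “the ligand does not bind tightly”.

The flask gave c 28.9%, eP 95.3% and eS 16.1%.

    free catalyst + left-handed substrate ⇌ catalyst intermediate A (K = 46.0 L mol⁻¹, k = 0.321 L mol⁻¹ s⁻¹)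
    free catalyst + right-handed substrate ⇌ catalyst intermediate B (K = 33.0 L mol⁻¹, k = 5.92 L mol⁻¹ s⁻¹)
    reagent + catalyst intermediate A → free catalyst + left-handed product (k = 1.99 L mol⁻¹ s⁻¹)
    reagent + catalyst intermediate B → free catalyst + right-handed product (k = 0.0406 L mol⁻¹ s⁻¹)
    gas ⇌ reagent, rate k5*(csat - [reagent]) (kL = 0.0169 s⁻¹)
    left-handed substrate ⇌ right-handed substrate (k = 4.31 × 10⁻⁵ s⁻¹)
    free catalyst + added ligand ⇌ idle complex, settled at all times (K = 730 L mol⁻¹)

That c is a count of 11.6 in this flask. The product of this flask stood at an excess eP of 95.3% because catalyst intermediate B ran back to free catalyst and right-handed substrate: with that backward run struck out, the same flask gave −95.0%, so the other hand led. For the neighbour flask charged with 6.0 × 10⁻⁴ M of free catalyst, the larch count gives 16.4%, and that neighbour reached 18.6%, a count of 12.4.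

Readings and results stem from a simulated flask with made-up constants, and the scatter is random.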